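Time stops helping the teal run: from 60.0 min to 80.0 min target gains 0.6 percentage points. So I ask what a longer wait cannot change, and I must choose how the next flask is charged.

| flask | starting material | second substrate | reagent | free catalyst | remark | time |
|---|---|---|---|---|---|---|
| teal | 0.40 M | 0.20 M | 0.40 M | 0.88 mM | run made earlier |  |
| red | 0.40 M | 0.20 M | 0.40 M | 0.44 mM | run made earlier |  |
| amber | 0.40 M | 0.20 M | 0.40 M | 0.66 mM | run made earlier |  |
| blue | 0.40 M | 0.20 M | 0.20 M | 0.88 mM | run made earlier |  |
| south | 0.40 M (fed, over 25 min) | 0.200 M | 0.400 M | 0.88 mM | all else is in the flask from the start; the feed brings no volume worth counting | 2.0 h |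
| south-west | 0.40 M | 0.200 M | 0.400 M | 0.88 mM | everything together at the start | 2.0 h |
| north | 0.40 M | 0.200 M | 0.400 M (fed, over 25 min) | 0.88 mM | all else is in the flask from the start; the feed brings no volume worth counting | 2.0 h |

| run | time / min | target / % | over-reaction product / % |
|---|---|---|---|
| teal | 5.00 | 23.4 | 0.7 |
| teal | 15.0 | 43.9 | 6.4 |
| teal | 25.0 | 52.0 | 10.2 |
| teal | 40.0 | 56.9 | 13.0 |
| teal | 60.0 | 58.3 | 14.3 |
| teal | 80.0 | 58.9 | 14.8 |
| red | 20.0 | 28.1 | 7.5 |
| red | 40.0 | 32.5 | 14.1 |
| red | 60.0 | 31.1 | 19.1 |
| red | 80.0 | 29.8 | 22.8 |
| red | 90.0 | 28.8 | 23.4 |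
| red | 120 | 26.5 | 26.7 |
| amber | 10.0 | 29.0 | 3.6 |
| amber | 15.0 | 35.4 | 5.3 |
| amber | 25.0 | 42.2 | 10.0 |
| amber | 40.0 | 45.8 | 14.2 |
| amber | 80.0 | 46.6 | 19.5 |
| amber | 120 | 45.8 | 20.8 |
| blue | 10.0 | 33.2 | 1.3 |
| blue | 20.0 | 42.4 | 2.0 |
| blue | 30.0 | 42.6 | 1.9 |
| blue | 60.0 | 43.0 | 1.5 |
| blue | 120 | 43.3 | 1.5 |

(readings scatter by 0.3 percentage points)

- the flask that comes out highest in share of target in target plus over-reaction product, or "all alike" when all lie within 1.5 percentage points (south / south-west / north / all alike)
- share of target in target plus over-reaction product at the end, south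
- share of target in target plus over-reaction product at the end, south-west
- share of target in target plus over-reaction product at the end, north

Reagent goes three ways: one for each target made, one more for each over-reaction product, one for each second product. If reagent is the limiting reagent in teal, as the flat end suggests, the balance leaves c(second product) = 0.0460 M. In blue, the same balance on its last readings gives 0.0148 M, which is less.

Teal converted 0.295 M of starting material, so it has 0.0592 M of what I call spare reagent: the reagent charge less c(starting material converted) less c(second product). Spare reagent either stands unreacted or has become over-reaction product, so on the assumption that reagent is used up the share of target is one minus spare over converted. For south-west, which repeats teal, that gives 79.9 %.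

North also starts short of reagent, so I assume blue's second product, teal's conversion and, again, reagent used up. Its spare reagent is then 0.0904 M, more than teal's, and its share 69.4 %. No run reads the second product for south, so I give it no number. I keep south-west.

The forecast chooses north, with 64 % for south, 79.9 % for south-west and 83 % for north: “North keeps reagent low early, while catalyst is active, and leaves little afterwards”. We part on north.

The flasks give 72.9 % for south, 79.4 % for south-west and 66.3 % for north, so south-west comes out highest.

    starting material + free catalyst ⇌ catalyst intermediate A (K = 2.40 L mol⁻¹, k = 1.70 L mol⁻¹ s⁻¹)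
    reagent + target → over-reaction product (k = 0.00120 L mol⁻¹ s⁻¹)
    reagent + catalyst intermediate A → free catalyst + target (k = 51.0 L mol⁻¹ s⁻¹)
    second substrate + free catalyst ⇌ catalyst intermediate B (K = 2.20 L mol⁻¹, k = 3.00 L mol⁻¹ s⁻¹)
    reagent + catalyst intermediate B → free catalyst + second product (k = 0.960 L mol⁻¹ s⁻¹)
    catalyst intermediate B → spent catalyst (k = 0.00270 s⁻¹)

In north at 0.417 h, 42.7 % of the reagent stands in the flask with 65.0 % of the catalyst spent. By 2.00 h over-reaction product has climbed from 4.87 % to 22.6 %, while target goes from 44.2 % to 44.5 %. North's spare reagent, from its end state, is 0.108 M, more than teal's 0.0592 M; that is 27.0 % of the starting material charged, and over-reaction product reads 26.8 % at 20.0 h. The neighbour flask, south-west with 0.24 M of reagent, has 0.0121 M spare and gives a share of 94.2 %.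

(The readings come from a simulation with constants of no real substance.)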